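**Plan**

- Retrosynthesis first cuts the two aryl–CH2 bonds at ring B (to ring A and to ring C), then the C‑acetyl bond of ring A. Ring A, numbered as its dienone (C1 carbonyl, C6 quaternary), is then opened at C1–C2, C3–C4 and C1–C6, leading back to ethoxyacetylene and a 3‑ethoxycyclobutenone, itself from methyl geranyl ketene (propionic acid plus geranyl bromide).
- Enabling feature: ring A is a cyclohexane‑1,3,5‑trione whose carbon between two of the carbonyl carbons is quaternary (methyl, geranyl). It is the hydrolysed form of a 3,5‑diethoxy‑6,6‑disubstituted cyclohexa‑2,4‑dienone, the product of a cyclobutenone–alkoxyalkyne ring expansion that cannot aromatise.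
- Forward order: ring A is built first (steps 1–7). Ring C (the 2,2‑dimethylchromene) is made from butyrylphloroglucinol by tosyl‑directed annulation with prenal and joined to ring B through a Mannich base (steps 8–12). The last step links ring A to the ring B–ring C dimer through a methylene carbon.
- Stereochemistry: the only stereocentre, the quaternary carbon of ring A, forms racemic in the ring expansion and disappears in the symmetric trione. It is then set by an enantiotopic‑carbon‑selective O‑to‑C acetyl shift under a chiral 4‑aminopyridine, and as a quaternary carbon it cannot epimerise afterwards. The (E)‑alkene comes unchanged from geranyl bromide.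

Key step: step 4

Assumption: ring A is drawn in the enol tautomer of the target SMILES and the descriptor (R) refers to that drawing; the catalyst enantiomer used in step 7 is the one that favours the required enantiotopic carbon.

**Step 1**
Reactants: 1 propionic acid; 2 geranyl bromide
Product: 4 (4E)-2,5,9-trimethyldeca-4,8-dienoic acid (racemic), via dilithium propanoate enediolate 3 (not isolated)
Conditions: LiN(i-Pr)2 (LDA, 2.1 equiv), THF, 0 °C to 40 °C; then 2, 0 °C to rt; aq. HCl
Reagents that add atoms: none
Why: Alkylation of a carboxylic acid dianion, in which the enediolate carbon displaces the primary allylic bromide by SN2 without touching the (E)-alkene; the new stereocentre is racemic and is destroyed in step 3.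

**Step 2**
Reactants: 4 (4E)-2,5,9-trimethyldeca-4,8-dienoic acid
Product: 5 (4E)-2,5,9-trimethyldeca-4,8-dienoyl chloride (racemic)
Conditions: (COCl)2 (1.2 equiv), HCONMe2 (DMF, cat.), CH2Cl2, 0 °C to rt; evaporate, use crude
Reagents that add atoms: oxalyl chloride, O=C(Cl)C(Cl)=O
Why: Standard acid chloride formation through the chloroiminium (Vilsmeier-type) activator, under which the trisubstituted alkenes should survive brief contact with HCl at or below room temperature.

**Step 3**
Reactants: 5 (4E)-2,5,9-trimethyldeca-4,8-dienoyl chloride; 6 ethoxyacetylene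
Product: 8 3-ethoxy-4-[(2E)-3,7-dimethylocta-2,6-dien-1-yl]-4-methylcyclobut-2-en-1-one (racemic), via methyl geranyl ketene 7 (not isolated)
Conditions: Et3N (1.3 equiv), 6 (3 equiv, hexanes solution), CH2Cl2, 0 °C to 40 °C, sealed vessel
Reagents that add atoms: none
Why: Dehydrochlorination of the α-branched acid chloride gives the dialkylketene, which the electron-rich alkyne traps in a regioselective thermal [2+2] cycloaddition (ketene carbonyl carbon to alkyne CH), the usual entry to 3-alkoxy-4,4-dialkylcyclobutenones; the quaternary stereocentre is racemic and is lost again in step 4.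

**Step 4**
Reactants: 8 3-ethoxy-4-geranyl-4-methylcyclobut-2-en-1-one; 6 ethoxyacetylene
Product: 12 3,5-diethoxy-6-[(2E)-3,7-dimethylocta-2,6-dien-1-yl]-6-methylcyclohexa-2,4-dien-1-one (racemic), via vinylketene 9 (not isolated), via 4-vinylcyclobutenone 10 (not isolated), via dienylketene 11 (not isolated)
Conditions: 6 (3 equiv), toluene, 80–90 °C, sealed tube
Reagents that add atoms: none
Why: Thermal 4π electrocyclic opening of 8 gives vinylketene 9, whose ketene C=C adds the alkyne in a [2+2] cycloaddition to 10; a second 4π opening gives dienylketene 11, so that the C1–C2 and C3–C4 bonds of 12 are new and both alkyne carbons sit between the former ketene carbon and the former cyclobutenone CH. The closest known reaction type is the Danheiser annulation of cyclobutenones with alkoxyacetylenes, which ends at the cyclohexa-2,4-dienone when the terminal carbon is fully substituted. The one ring formed, the six-membered carbocycle of ring A, closes by thermal disrotatory 6π electrocyclisation of 11, joining the ketene carbon to the carbon carrying methyl and geranyl (C1–C6). That carbon becomes a stereocentre, but nothing controls it, so 12 is expected racemic; this costs nothing because hydrolysis in step 5 removes the centre. The step needs the alkyne CH to bond to the ketene carbonyl carbon, which the polarising ethoxy group secures, and it needs bimolecular trapping to outrun [1,5]-hydrogen shift or cycloaddition of the ketene to the geranyl alkenes, which the excess alkyne and the unfavourable tether lengths to both alkenes should secure.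

**Step 5**
Reactants: 12 3,5-diethoxy-6-geranyl-6-methylcyclohexa-2,4-dien-1-one
Product: 13 2-[(2E)-3,7-dimethylocta-2,6-dien-1-yl]-2-methylcyclohexane-1,3,5-trione (achiral)
Conditions: 0.5 M aq. HCl, THF, rt
Reagents that add atoms: water, O
Why: Acid hydrolysis of the two vinylogous ester enol ethers, mild enough to leave the geranyl alkenes alone, gives the mirror-symmetric trione in which the former stereocentre has become a prochiral carbon.

**Step 6**
Reactants: 13 2-geranyl-2-methylcyclohexane-1,3,5-trione
Product: 14 4-[(2E)-3,7-dimethylocta-2,6-dien-1-yl]-4-methyl-3,5-dioxocyclohex-1-en-1-yl acetate (no fixed configuration)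
Conditions: AcCl (1.0 equiv), Et3N (1.1 equiv), CH2Cl2, −78 °C to 0 °C
Reagents that add atoms: acetyl chloride, CC(Cl)=O
Why: Kinetic O-acylation of the trione enolate at its least hindered oxygen gives the enol ester, as in the first stage of 2-acylcyclohexane-1,3-dione syntheses; any O-regioisomer converges in step 7, and no configuration is fixed because the enol ester tautomers interconvert.

**Step 7**
Reactants: 14 enol acetate of the trione
Product: 15 (4R)-2-acetyl-4-[(2E)-3,7-dimethylocta-2,6-dien-1-yl]-3,5-dihydroxy-4-methylcyclohexa-2,5-dien-1-one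
Conditions: 3-(1-acetoxy-2,2,2-triphenylethyl)-4-(dimethylamino)pyridine (TADMAP, 10 mol %; catalyst enantiomer chosen for (4R)-15), Et3N (1.2 equiv), toluene, −20 °C; dilute HCl wash
Reagents that add atoms: none
Why: Proposed new method: the catalyst takes the acetyl group from the enol ester to give a chiral N-acetylpyridinium ion paired with the mirror-symmetric trione enolate, whose two nucleophilic ring carbons are enantiotopic; C–C bond formation inside this contact ion pair at one of them, made irreversible when Et3N deprotonates the acidic tricarbonyl product, fixes the configuration of the quaternary carbon; the closest known reaction types are the DMAP- or cyanide-catalysed enol ester to 2-acyl-1,3-dione rearrangement and the enantioselective Steglich rearrangement of enol esters with chiral 4-aminopyridines, neither of which has been used to choose between enantiotopic carbons of a trione.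

**Step 8**
Reactants: 16 1-(2,4,6-trihydroxyphenyl)butan-1-one (butyrylphloroglucinol)
Product: 17 4-butanoyl-3,5-dihydroxyphenyl 4-methylbenzenesulfonate
Conditions: TsCl (1.0 equiv), K2CO3 (1.1 equiv), acetone, 0 °C to rt
Reagents that add atoms: p-toluenesulfonyl chloride, Cc1ccc(cc1)S(Cl)(=O)=O
Why: Selective sulfonylation of the hydroxyl para to the acyl group, the most acidic one and the only one not hydrogen-bonded to the ketone, leaves a symmetric resorcinol from which the chromene annulation can give only one regioisomer.

**Step 9**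
Reactants: 17 4-butanoyl-3,5-dihydroxyphenyl tosylate; 18 3-methylbut-2-enal (prenal)
Product: 20 8-butanoyl-7-hydroxy-2,2-dimethyl-2H-chromen-5-yl 4-methylbenzenesulfonate, via ortho-quinone methide 19 (not isolated)
Conditions: 18 (1.5 equiv), ethylenediammonium diacetate (EDDA, 20 mol %), toluene, reflux
Reagents that add atoms: none
Why: Iminium-mediated Knoevenagel-type condensation at the ring carbon followed by oxa-6π electrocyclisation through the oxygen ortho to the ketone, which places the butanoyl group at C8 and leaves C6 free; no stereocentre is formed.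

**Step 10**
Reactants: 20 chromenyl tosylate
Product: 21 1-(5,7-dihydroxy-2,2-dimethyl-2H-chromen-8-yl)butan-1-one
Conditions: KOH (3 equiv), EtOH/H2O, 60 °C; then dilute HCl
Reagents that add atoms: none
Why: Hydroxide attacks sulfur of the aryl sulfonate activated by the para ketone (S–O cleavage) and releases the phenol, while the chromene alkene and the ketone are stable to base.

**Step 11**
Reactants: 21 1-(5,7-dihydroxy-2,2-dimethyl-2H-chromen-8-yl)butan-1-one
Product: 22 1-{6-[(dimethylamino)methyl]-5,7-dihydroxy-2,2-dimethyl-2H-chromen-8-yl}butan-1-one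
Conditions: Me2N=CH2+ I− (Eschenmoser's salt, 1.05 equiv), Et3N (1.1 equiv), CH2Cl2, 0 °C to rt
Reagents that add atoms: N,N-dimethylmethyleneiminium iodide (Eschenmoser's salt), C=[N+](C)C.[I-]
Why: Mannich aminomethylation with a preformed iminium ion at the only free ring position, which is activated by both flanking hydroxyls.

**Step 12**
Reactants: 22 chromene Mannich base; 16 1-(2,4,6-trihydroxyphenyl)butan-1-one
Product: 24 1-{3-[(8-butanoyl-5,7-dihydroxy-2,2-dimethyl-2H-chromen-6-yl)methyl]-2,4,6-trihydroxyphenyl}butan-1-one, via ortho-quinone methide 23 (not isolated)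
Conditions: 16 (4 equiv), 1,4-dioxane, 90 °C
Reagents that add atoms: none
Why: Thermal loss of dimethylamine from the phenolic Mannich base gives an ortho-quinone methide that is trapped by Michael addition of a ring carbon of the phloroglucinol and rearomatises, the excess of 16 limiting double alkylation.

**Step 13**
Reactants: 15 (4R)-acetyl trione of ring A; 24 ring B–ring C dimer
Product: 27 target CNP0103039.1, via ring A Mannich base 25 (not isolated), via methylidene trione 26 (not isolated)
Conditions: 15, Me2N=CH2+ I− (1.0 equiv), MeCN, 0 °C to rt; then 24 (1.1 equiv), 45 °C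
Reagents that add atoms: N,N-dimethylmethyleneiminium iodide (Eschenmoser's salt), C=[N+](C)C.[I-]
Why: Mannich reaction at the single nucleophilic ring carbon of 15, elimination of dimethylamine to the 2-methylidene-1,3-dione and Michael addition of the only free aromatic carbon of 24, the usual way to bridge a cyclic 1,3-dicarbonyl and a phloroglucinol with one methylene; the quaternary stereocentre is not involved and keeps its configuration.

**Compound list**

1 | propionic acid | CCC(=O)O | starting material
2 | geranyl bromide, (2E)-1-bromo-3,7-dimethylocta-2,6-diene | BrC/C=C(\C)CCC=C(C)C | starting material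
3 | dilithium propanoate enediolate | CC=C([O-])[O-].[Li+].[Li+] | intermediate (not isolated)
4 | (4E)-2,5,9-trimethyldeca-4,8-dienoic acid (racemic) | CC(C/C=C(\C)CCC=C(C)C)C(=O)O | intermediate
5 | (4E)-2,5,9-trimethyldeca-4,8-dienoyl chloride (racemic) | CC(C/C=C(\C)CCC=C(C)C)C(Cl)=O | intermediate
6 | ethoxyacetylene | C#COCC | starting material
7 | methyl geranyl ketene, (4E)-2,5,9-trimethyldeca-1,4,8-trien-1-one | CC(C/C=C(\C)CCC=C(C)C)=C=O | intermediate (not isolated)
8 | 3-ethoxy-4-[(2E)-3,7-dimethylocta-2,6-dien-1-yl]-4-methylcyclobut-2-en-1-one (racemic) | CCOC1=CC(=O)C1(C)C/C=C(\C)CCC=C(C)C | intermediate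
9 | vinylketene, (6E)-3-ethoxy-4,7,11-trimethyldodeca-1,3,6,10-tetraen-1-one (C3=C4 geometry not fixed) | O=C=CC(OCC)=C(C)C/C=C(\C)CCC=C(C)C | intermediate (not isolated)
10 | 3-ethoxy-4-[(4E)-1-ethoxy-2,5,9-trimethyldeca-1,4,8-trien-1-yl]cyclobut-2-en-1-one (racemic) | O=C1C=C(OCC)C1C(OCC)=C(C)C/C=C(\C)CCC=C(C)C | intermediate (not isolated)
11 | dienylketene, (8E)-3,5-diethoxy-6,9,13-trimethyltetradeca-1,3,5,8,12-pentaen-1-one, C2 and C5 cis across C3=C4 | O=C=C/C(OCC)=C\C(OCC)=C(C)C/C=C(\C)CCC=C(C)C | intermediate (not isolated)
12 | 3,5-diethoxy-6-[(2E)-3,7-dimethylocta-2,6-dien-1-yl]-6-methylcyclohexa-2,4-dien-1-one (racemic) | CCOC1=CC(OCC)=CC(=O)C1(C)C/C=C(\C)CCC=C(C)C | intermediate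
13 | 2-[(2E)-3,7-dimethylocta-2,6-dien-1-yl]-2-methylcyclohexane-1,3,5-trione (achiral, drawn as triketone) | O=C1CC(=O)C(C)(C/C=C(\C)CCC=C(C)C)C(=O)C1 | intermediate
14 | 4-[(2E)-3,7-dimethylocta-2,6-dien-1-yl]-4-methyl-3,5-dioxocyclohex-1-en-1-yl acetate (tautomerically mobile, no fixed configuration) | CC(=O)OC1=CC(=O)C(C)(C/C=C(\C)CCC=C(C)C)C(=O)C1 | intermediate
15 | (4R)-2-acetyl-4-[(2E)-3,7-dimethylocta-2,6-dien-1-yl]-3,5-dihydroxy-4-methylcyclohexa-2,5-dien-1-one | O=C1C=C(O)[C@@](C)(C/C=C(\C)CCC=C(C)C)C(O)=C1C(C)=O | intermediate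
16 | 1-(2,4,6-trihydroxyphenyl)butan-1-one (butyrylphloroglucinol) | CCCC(=O)c1c(O)cc(O)cc1O | starting material
17 | 4-butanoyl-3,5-dihydroxyphenyl 4-methylbenzenesulfonate | CCCC(=O)c1c(O)cc(OS(=O)(=O)c2ccc(C)cc2)cc1O | intermediate
18 | 3-methylbut-2-enal (prenal) | CC(C)=CC=O | starting material
19 | 4-butanoyl-3-hydroxy-6-(3-methylbut-2-en-1-ylidene)-5-oxocyclohexa-1,3-dien-1-yl 4-methylbenzenesulfonate (ortho-quinone methide) | CCCC(=O)C1=C(O)C=C(OS(=O)(=O)c2ccc(C)cc2)C(=CC=C(C)C)C1=O | intermediate (not isolated)
20 | 8-butanoyl-7-hydroxy-2,2-dimethyl-2H-chromen-5-yl 4-methylbenzenesulfonate | CCCC(=O)c1c(O)cc(OS(=O)(=O)c3ccc(C)cc3)c2c1OC(C)(C)C=C2 | intermediate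
21 | 1-(5,7-dihydroxy-2,2-dimethyl-2H-chromen-8-yl)butan-1-one | CCCC(=O)c1c(O)cc(O)c2c1OC(C)(C)C=C2 | intermediate
22 | 1-{6-[(dimethylamino)methyl]-5,7-dihydroxy-2,2-dimethyl-2H-chromen-8-yl}butan-1-one | CCCC(=O)c1c(O)c(CN(C)C)c(O)c2c1OC(C)(C)C=C2 | intermediate
23 | 8-butanoyl-7-hydroxy-2,2-dimethyl-6-methylidene-2H-chromen-5(6H)-one (ortho-quinone methide) | CCCC(=O)C1=C(O)C(=C)C(=O)C2=C1OC(C)(C)C=C2 | intermediate (not isolated)
24 | 1-{3-[(8-butanoyl-5,7-dihydroxy-2,2-dimethyl-2H-chromen-6-yl)methyl]-2,4,6-trihydroxyphenyl}butan-1-one | CCCC(=O)c1c(O)cc(O)c(Cc2c(O)c3c(c(C(=O)CCC)c2O)OC(C)(C)C=C3)c1O | intermediate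
25 | (4R)-2-acetyl-6-[(dimethylamino)methyl]-4-[(2E)-3,7-dimethylocta-2,6-dien-1-yl]-3,5-dihydroxy-4-methylcyclohexa-2,5-dien-1-one | CN(C)CC1=C(O)[C@@](C)(C/C=C(\C)CCC=C(C)C)C(O)=C(C(C)=O)C1=O | intermediate (not isolated)
26 | 2-acetyl-4-[(2E)-3,7-dimethylocta-2,6-dien-1-yl]-3-hydroxy-4-methyl-6-methylidenecyclohex-2-ene-1,5-dione (configuration as in 15) | C=C1C(=O)[C@@](C)(C/C=C(\C)CCC=C(C)C)C(O)=C(C(C)=O)C1=O | intermediate (not isolated)
27 | CNP0103039.1, (4R)-2-acetyl-6-{[3-butanoyl-5-[(8-butanoyl-5,7-dihydroxy-2,2-dimethyl-2H-chromen-6-yl)methyl]-2,4,6-trihydroxyphenyl]methyl}-4-[(2E)-3,7-dimethylocta-2,6-dien-1-yl]-3,5-dihydroxy-4-methylcyclohexa-2,5-dien-1-one | CCCC(=O)c1c(O)c(CC2=C(O)[C@@](C)(C/C=C(\C)CCC=C(C)C)C(O)=C(C(C)=O)C2=O)c(O)c(Cc2c(O)c3c(c(C(=O)CCC)c2O)OC(C)(C)C=C3)c1O | target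

**Step count**

Total: 13 steps. Longest linear sequence: 8 steps (steps 1–7 and 13); the ring C branch (steps 8–12) joins in step 13.

**Steps most likely to fail**

1. Step 7 (proposed new method). The catalyst-bound acetyl cation has to tell methyl from geranyl on a carbon two bonds away from the reacting carbon, so discrimination between the enantiotopic ring carbons may be weak. Uncatalysed acetyl transfer or a second acetylation would erode the result further. The fallback uses known chemistry, sets out from 14 and returns at 15. Enol acetate 14 is rearranged with achiral 4-(dimethylamino)pyridine (DMAP, 10 mol %) and Et3N in CH2Cl2, the standard enol ester to 2-acyl-1,3-dione rearrangement, to give racemic 2-acetyl-4-geranyl-3,5-dihydroxy-4-methylcyclohexa-2,5-dien-1-one F1. Preparative chromatography on a chiral stationary phase (amylose tris(3,5-dimethylphenylcarbamate), hexane/2-propanol/formic acid) then separates 15 from its (4S)-enantiomer F2.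

2. Step 4. The vinylketene may be diverted before the alkyne traps it, by [1,5]-hydrogen shift, dimerisation or cycloaddition to a geranyl alkene. The hindered cyclobutenone may also open only at temperatures where ethoxyacetylene fragments or where the geranyl group of the dienone migrates by [3,3] shift. The fallback replaces the pericyclic cascade by an anionic ring construction, sets out from 2 and returns at 13. Geranyl bromide 2 alkylates methyl 2-methyl-3-oxobutanoate (K2CO3, acetone) to methyl (4E)-2-acetyl-2,5,9-trimethyldeca-4,8-dienoate F3. Its lithium enolate (LiN(i-Pr)2, THF, −78 °C) is acetylated with N-methoxy-N-methylacetamide to methyl 2-geranyl-2-methyl-3,5-dioxohexanoate F4. The dianion of this diketone (LiN(i-Pr)2, 2.2 equiv) closes onto the ester in a Dieckmann-type condensation to give trione 13.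

3. Step 13. The methylidene trione may condense with itself by hetero-Diels–Alder dimerisation or add to the chromene alkene, unconsumed iminium salt may aminomethylate 24, and methylene bridges may exchange between rings on prolonged heating. The fallback reverses the polarity of the last union, sets out from 24 and returns at 27. Dimer 24 is aminomethylated at its one free aromatic carbon (Me2N=CH2+ I−, Et3N, CH2Cl2) to the isolable 1-{3-[(8-butanoyl-5,7-dihydroxy-2,2-dimethyl-2H-chromen-6-yl)methyl]-5-[(dimethylamino)methyl]-2,4,6-trihydroxyphenyl}butan-1-one F5. Warming F5 with 15 in 1,4-dioxane releases the ring B ortho-quinone methide F6, which the nucleophilic ring carbon of 15 traps to give 27, so that ring A never acts as an electrophile.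

**Further compounds**

F1 | step 7 | racemic 2-acetyl-4-[(2E)-3,7-dimethylocta-2,6-dien-1-yl]-3,5-dihydroxy-4-methylcyclohexa-2,5-dien-1-one | O=C1C=C(O)C(C)(C/C=C(\C)CCC=C(C)C)C(O)=C1C(C)=O
F2 | step 7 | (4S)-2-acetyl-4-[(2E)-3,7-dimethylocta-2,6-dien-1-yl]-3,5-dihydroxy-4-methylcyclohexa-2,5-dien-1-one | O=C1C=C(O)[C@](C)(C/C=C(\C)CCC=C(C)C)C(O)=C1C(C)=O
F3 | step 4 | methyl (4E)-2-acetyl-2,5,9-trimethyldeca-4,8-dienoate (racemic) | COC(=O)C(C)(C/C=C(\C)CCC=C(C)C)C(C)=O
F4 | step 4 | methyl 2-[(2E)-3,7-dimethylocta-2,6-dien-1-yl]-2-methyl-3,5-dioxohexanoate (racemic) | COC(=O)C(C)(C/C=C(\C)CCC=C(C)C)C(=O)CC(C)=O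
F5 | step 13 | 1-{3-[(8-butanoyl-5,7-dihydroxy-2,2-dimethyl-2H-chromen-6-yl)methyl]-5-[(dimethylamino)methyl]-2,4,6-trihydroxyphenyl}butan-1-one | CCCC(=O)c1c(O)c(CN(C)C)c(O)c(Cc2c(O)c3c(c(C(=O)CCC)c2O)OC(C)(C)C=C3)c1O
F6 | step 13 | ring B ortho-quinone methide from F5 | CCCC(=O)C1=C(O)C(=C)C(=O)C(Cc2c(O)c3c(c(C(=O)CCC)c2O)OC(C)(C)C=C3)=C1O
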